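**Plan**
- Cuts, in retrosynthetic order: CHO back to CO2Me; C2–Br back to the lactam C=O of an oxindole-3-carboxylate; C3–C3a (retro-Wolff); C3=N2; C3–C4 of a 4-hydroxyquinolin-2-one (retro-Dieckmann); N–CH3, N–acetyl and one C–Br of an anthranilate.
- Enabling feature: in the five-membered ring, C3 sits between the benzo carbon C3a and C2, which is at the carbonyl oxidation level (C–Br). C3 also carries a single exocyclic carbonyl carbon. A quinoline-2,4-dione whose ketone carbon C4 is squeezed out of the six-membered ring by an aryl shift leaves exactly this arrangement.
- The six-membered lactam is closed at an ester carbonyl, not at an arene C–H. The anthranilate therefore fixes the 6,7-dibromo pattern, and the electron-poor benzene ring never has to act as a nucleophile in a ring closure.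
- Forward order of rings: purchased benzene ring, six-membered lactam (step 4), contraction to the five-membered lactam (step 6), aromatisation to the indole (step 7), then ester to aldehyde (steps 8 and 9).
- Atom origin: the acetyl C=O and CH3 become C2 and C3, and the benzoate carbonyl carbon becomes the CHO carbon.
- Stereochemistry: the target is achiral. The only stereocentre passed, C3 of the oxindole ester, is racemic, enolisable and erased in step 7.

Key step: step 6

Assumption: 6 is drawn as the 4-hydroxy-2-quinolone tautomer and 9 as the keto-lactam tautomer; both should equilibrate with their other tautomers, which does not affect any step.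

Step 1
Reactants: 1 methyl 2-amino-4-bromobenzoate
Product: 2 methyl 2-amino-4,5-dibromobenzoate
Conditions: NBS (1.0 equiv), DMF, 0 °C to rt
Reagents that add atoms: N-bromosuccinimide, O=C1CCC(=O)N1Br
Why: Electrophilic aromatic bromination of a free aniline: NH2 directs to its para position C5, which the meta-directing ester and the ortho/para-directing C4 bromine also favour, whereas the only other activated site, C3, is wedged between NH2 and Br.

Step 2
Reactants: 2 methyl 2-amino-4,5-dibromobenzoate; 3 acetic anhydride
Product: 4 methyl 2-acetamido-4,5-dibromobenzoate
Conditions: Ac2O (2 equiv), toluene, 100 °C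
Reagents that add atoms: none
Why: N-Acylation of the aniline with an anhydride, which installs the two carbons that become C2 and C3 of the heterocycle and leaves a single acidic N–H for the next step.

Step 3
Reactants: 4 methyl 2-acetamido-4,5-dibromobenzoate
Product: 5 methyl 4,5-dibromo-2-(N-methylacetamido)benzoate
Conditions: NaH (1.05 equiv), MeI (1.2 equiv), DMF, 0 °C to rt
Reagents that add atoms: iodomethane, CI
Why: SN2 N-alkylation of the sodium anilide, which cannot overshoot because only one N–H is present and one equivalent of NaH removes this proton and not the far less acidic acetyl C–H.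

Step 4
Reactants: 5 methyl 4,5-dibromo-2-(N-methylacetamido)benzoate
Product: 6 6,7-dibromo-4-hydroxy-1-methylquinolin-2(1H)-one
Conditions: KN(SiMe3)2 (2.5 equiv), THF, −78 °C to rt; then 1 M HCl
Reagents that add atoms: none
Why: Dieckmann-type (intramolecular Claisen) condensation: the N-methylanilide prefers the rotamer that holds the acetyl CH3 next to the arene, its enolate attacks the ortho ester in a 6-exo-trig closure, and deprotonation of the acidic product drives the equilibrium, so the ring closes with fixed regiochemistry and asks nothing of the electron-poor arene.

Step 5
Reactants: 6 6,7-dibromo-4-hydroxy-1-methylquinolin-2(1H)-one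
Product: 7 6,7-dibromo-3-diazo-1-methylquinoline-2,4(1H,3H)-dione
Conditions: 4-acetamidobenzenesulfonyl azide (1.2 equiv), Et3N (1.5 equiv), MeCN, 0 °C to rt
Reagents that add atoms: 4-acetamidobenzenesulfonyl azide, CC(=O)Nc1ccc(cc1)S(=O)(=O)N=[N+]=[N-]
Why: Regitz diazo transfer: the ammonium enolate of the cyclic 1,3-dicarbonyl system attacks the terminal nitrogen of the sulfonyl azide through C3, and the adduct fragments to the 2-diazo-1,3-dicarbonyl compound and the sulfonamide, which a basic wash removes.

Step 6
Reactants: 7 6,7-dibromo-3-diazo-1-methylquinoline-2,4(1H,3H)-dione
Product: 9 methyl 5,6-dibromo-1-methyl-2-oxoindoline-3-carboxylate (racemic), via oxindol-3-ylidene ketene 8 (not isolated)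
Conditions: hν (365 nm LED), MeOH–MeCN 1:1, degassed, 20 °C
Reagents that add atoms: methanol, CO
Why: Excitation of the ring-locked s-Z diazo ketone expels N2 while the aryl carbon C4a shifts from the ketone carbon C4 to the diazo carbon C3 (Wolff rearrangement, concerted or by way of a very short-lived singlet acylcarbene), which creates the C3–C3a bond of the oxindole and turns the former C4 into the exocyclic ketene carbon of 8; methanol then adds to 8 and gives the malonate-type ester 9. The closest known reaction type is the photochemical or thermal ring contraction of cyclic 2-diazo-1,3-dicarbonyl compounds, which includes 3-diazoquinoline-2,4-diones going to oxindole-3-carboxylic acid derivatives. The five-membered lactam is closed by contraction of the six-membered lactam through a 1,2-shift and not by a cyclisation, so the low nucleophilicity of the dibrominated arene plays no part. C3 of 9 is a new stereocentre, but it forms as a racemate, is labile through the enol and disappears in step 7, so no control element is needed. The step needs migration of the aryl group on the ketone side in preference to the nitrogen on the lactam side, and the substrate secures this because the nitrogen lone pair is tied up in amide and anilide conjugation whereas the aryl ketone carbon releases its π-rich substituent readily. Light of 365 nm should be absorbed by the diazo chromophore and not by the C–Br bonds or by 9, and methanol in large excess should outrun attack of enolic 9 on the ketene.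

Step 7
Reactants: 9 methyl 5,6-dibromo-1-methyl-2-oxoindoline-3-carboxylate
Product: 11 methyl 2,5,6-tribromo-1-methylindole-3-carboxylate, via indol-2-yl dibromophosphate 10 (not isolated)
Conditions: POBr3 (2.5 equiv), 1,2-dichloroethane, 80 °C; then ice-cold aq. NaHCO3
Reagents that add atoms: phosphorus oxybromide, O=P(Br)(Br)Br
Why: Deoxygenative bromination of an enolised lactam, the standard POBr3 conversion of oxindoles into 2-bromoindoles: O-phosphorylation gives 10, bromide adds to C2 (iminium-like carbon and β-position of the unsaturated ester), and loss of dibromophosphate leaves the aromatic indole, which also erases the C3 stereocentre.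

Step 8
Reactants: 11 methyl 2,5,6-tribromo-1-methylindole-3-carboxylate
Product: 12 (2,5,6-tribromo-1-methylindol-3-yl)methanol
Conditions: iBu2AlH (3 equiv), CH2Cl2, −78 to 0 °C; then aq. potassium sodium tartrate
Reagents that add atoms: none
Why: Ester reduction with an electrophilic aluminium hydride, which should take the deactivated (vinylogous carbamate) ester to the primary alcohol without touching the three C–Br bonds, while low temperature and a neutral tartrate work-up keep the indol-3-ylmethanol from ionising.

Step 9
Reactants: 12 (2,5,6-tribromo-1-methylindol-3-yl)methanol
Product: 13 2,5,6-tribromo-1-methylindole-3-carbaldehyde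
Conditions: activated MnO2 (15 equiv), CH2Cl2, rt
Reagents that add atoms: none
Why: Heterogeneous MnO2 oxidation of a benzylic-type (indol-3-yl) carbinol, which stops at the aldehyde because the product is a vinylogous formamide that forms no hydrate, and which leaves aryl and heteroaryl bromides alone.

**Compound list**
1 | methyl 2-amino-4-bromobenzoate | COC(=O)c1ccc(Br)cc1N | starting material
2 | methyl 2-amino-4,5-dibromobenzoate | COC(=O)c1cc(Br)c(Br)cc1N | intermediate
3 | acetic anhydride | CC(=O)OC(C)=O | starting material
4 | methyl 2-acetamido-4,5-dibromobenzoate | COC(=O)c1cc(Br)c(Br)cc1NC(C)=O | intermediate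
5 | methyl 4,5-dibromo-2-(N-methylacetamido)benzoate | COC(=O)c1cc(Br)c(Br)cc1N(C)C(C)=O | intermediate
6 | 6,7-dibromo-4-hydroxy-1-methylquinolin-2(1H)-one | Cn1c(=O)cc(O)c2cc(Br)c(Br)cc21 | intermediate
7 | 6,7-dibromo-3-diazo-1-methylquinoline-2,4(1H,3H)-dione | CN1C(=O)C(=[N+]=[N-])C(=O)c2cc(Br)c(Br)cc21 | intermediate
8 | 5,6-dibromo-1-methyl-3-(oxomethylidene)indolin-2-one (ketene, formed in the flask) | CN1C(=O)C(=C=O)c2cc(Br)c(Br)cc21 | intermediate
9 | methyl 5,6-dibromo-1-methyl-2-oxoindoline-3-carboxylate (racemic, enolisable at C3) | COC(=O)C1C(=O)N(C)c2cc(Br)c(Br)cc21 | intermediate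
10 | methyl 5,6-dibromo-2-(dibromophosphoryloxy)-1-methylindole-3-carboxylate (formed in the flask) | COC(=O)c1c(OP(=O)(Br)Br)n(C)c2cc(Br)c(Br)cc12 | intermediate
11 | methyl 2,5,6-tribromo-1-methylindole-3-carboxylate | COC(=O)c1c(Br)n(C)c2cc(Br)c(Br)cc12 | intermediate
12 | (2,5,6-tribromo-1-methylindol-3-yl)methanol | OCc1c(Br)n(C)c2cc(Br)c(Br)cc12 | intermediate
13 | 2,5,6-tribromo-1-methylindole-3-carbaldehyde | Cn1c(Br)c(C=O)c2cc(Br)c(Br)cc21 | target

Total step count: 9
Longest linear sequence: 9 steps (1 to 13)

**Steps most likely to fail**

**Step 6.**
- Methanol may capture the excited diazo compound or the carbene (O–H insertion or reduction) before the aryl group shifts.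
- The brominated aryl ketone chromophore may lose bromine under irradiation.
- The enolic product may be acylated by the ketene.

The fallback contracts the ring without light and without a carbene, by a benzilic ester rearrangement. It sets out from 7. Dimethyldioxirane in acetone should exchange the diazo group for oxygen and give 6,7-dibromo-1-methylquinoline-2,3,4(1H)-trione F1. NaOMe in MeOH should then trigger the 1,2-shift of the vicinal tricarbonyl system, the reaction type by which alloxan contracts to alloxanic acid. This would give methyl 5,6-dibromo-3-hydroxy-1-methyl-2-oxoindoline-3-carboxylate F2 as a racemate. Acetylation with Ac2O and DMAP gives methyl 3-acetoxy-5,6-dibromo-1-methyl-2-oxoindoline-3-carboxylate F3. Reductive cleavage of the α-acyloxy group with SmI2 in THF–MeOH at −78 °C, conditions that leave aryl bromides alone, brings the sequence back to the route at 9.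

**Step 7.**
- O-Activation of the strongly hydrogen-bonded enol may be sluggish.
- The hydrogen bromide released may cleave the methyl ester, and decarboxylation would follow.

The fallback accepts the loss of the ester carbon and brings in bromine and the formyl carbon together. It sets out from 9. Hydrolysis and decarboxylation in refluxing aqueous HCl–AcOH give 5,6-dibromo-1-methylindolin-2-one F4. Vilsmeier–Haack–Arnold bromoformylation with POBr3 and DMF in CHCl3, a standard conversion of oxindoles into 2-bromoindole-3-carbaldehydes, gives N,N-dimethyl-1-(2,5,6-tribromo-1-methylindol-3-yl)methaniminium bromide F5. Hydrolysis with aqueous NaHCO3 rejoins the route at 13 and skips 11 and 12.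

**Step 8.**
- The aluminium alkoxide may ionise to a 3-methyleneindoleninium ion that takes up a second hydride, which would over-reduce the side chain.
- Hydride may attack the C2–Br bond.
- The carbinol may self-condense during isolation.

The fallback halts the reduction at the aldehyde level through a chelated tetrahedral intermediate, with no reduce-and-reoxidise sequence. It sets out from 11. Aminolysis with the aluminium amide made from AlMe3 and MeNH(OMe)·HCl in toluene gives 2,5,6-tribromo-N-methoxy-N,1-dimethylindole-3-carboxamide F6. Treatment with iBu2AlH (1.2 equiv) in THF at −78 °C, followed by aqueous work-up, rejoins the route at 13 and skips 12 and step 9.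

**Further compounds**
F1 | step 6 | 6,7-dibromo-1-methylquinoline-2,3,4(1H)-trione | CN1C(=O)C(=O)C(=O)c2cc(Br)c(Br)cc21
F2 | step 6 | methyl 5,6-dibromo-3-hydroxy-1-methyl-2-oxoindoline-3-carboxylate (racemic) | COC(=O)C1(O)C(=O)N(C)c2cc(Br)c(Br)cc21
F3 | step 6 | methyl 3-acetoxy-5,6-dibromo-1-methyl-2-oxoindoline-3-carboxylate (racemic) | COC(=O)C1(OC(C)=O)C(=O)N(C)c2cc(Br)c(Br)cc21
F4 | step 7 | 5,6-dibromo-1-methylindolin-2-one | CN1C(=O)Cc2cc(Br)c(Br)cc21
F5 | step 7 | N,N-dimethyl-1-(2,5,6-tribromo-1-methylindol-3-yl)methaniminium bromide | C[N+](C)=Cc1c(Br)n(C)c2cc(Br)c(Br)cc12.[Br-]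
F6 | step 8 | 2,5,6-tribromo-N-methoxy-N,1-dimethylindole-3-carboxamide | CON(C)C(=O)c1c(Br)n(C)c2cc(Br)c(Br)cc12
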